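**Retrosynthetic overview**

1. Ring letters: A = formyl/hydroxy/methyl benzoate ring, B = seven-membered dioxepinone, C = hexasubstituted arene, D = 2,2-dimethylpyran-4-one (chromanone locants O1, C2, C3, C4, C4a, C8, C8a). Enabling feature: on ring C the pyran oxygen O1 (on C8a) and the free 8-OH (on C8) are ortho neighbours, and the C4 carbonyl hangs on C4a, the other neighbour of C8a. C2 with both methyls can therefore be stored as the ketal carbon of a 2,2-dimethyl-1,3-benzodioxole bridging O1 and O8, beside an acetyl group that supplies C3 and C4.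
2. Ring D, bond C2–C3 (last step): target ⇐ acetyl acetonide depsidone 28, an isomer of the target. Opening the temporary dioxole ring gives an aryl oxocarbenium ion at O1, which the enol silane of the acetyl group captures; the same event frees the 8-OH.
3. Ring B: lactonisation of seco acid 27, in which the acetonide leaves only one phenol of ring C next to the ether oxygen, so only one lactone regioisomer can form ⇐ diaryl ether from SNAr of ring C phenol 15 on ring A fluoride 21.
4. Ring C fragment from 4-methylcatechol (acetonide, bromination/hydroxylation, benzylation, ortho-lithiation/hydroxylation, bromination); the acetyl group enters after ether formation by Stille coupling. Ring A fragment from 2,6-difluoro-4-methylbenzaldehyde (SNAr with benzyl alcohol, bromination, benzyloxycarbonylation).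
5. Order of ring formation: rings A and C are bought as arenes; temporary dioxole (step 1) → ring B (step 13) → ring D (step 14, dioxole consumed).

Key step: step 14

Remark: the target has no stereocentre, so no step sets or endangers configuration. 4-Methylcatechol, 2,6-difluoro-4-methylbenzaldehyde and tributyl(1-ethoxyvinyl)stannane are taken as commercial.

**Route**

Step 1
Reactants: 1 4-methylcatechol; 2 2,2-dimethoxypropane
Product: 3 2,2,5-trimethyl-1,3-benzodioxole
Conditions: TsOH·H2O (cat.), toluene, reflux, MeOH removed over 4 Å sieves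
Reagents that add atoms: 2,2-dimethoxypropane, COC(C)(C)OC
Why: Acid-catalysed transketalisation of a catechol (acetonide formation) is driven by removal of methanol and installs the dioxole carbon that later becomes C2 with its two methyl groups.

Step 2
Reactants: 3 2,2,5-trimethyl-1,3-benzodioxole; 4 N-bromosuccinimide
Product: 5 5-bromo-2,2,6-trimethyl-1,3-benzodioxole
Conditions: NBS, MeCN, 0 °C to rt, dark
Reagents that add atoms: N-bromosuccinimide, O=C1CCC(=O)N1Br
Why: Electrophilic aromatic bromination should go para to a dioxole oxygen and ortho to the methyl group, the usual pattern for 3,4-dioxygenated toluenes.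

Step 3
Reactants: 5 5-bromo-2,2,6-trimethyl-1,3-benzodioxole; 6 hydrogen peroxide
Product: 9 2,2,6-trimethyl-1,3-benzodioxol-5-ol, via aryllithium 7 (not isolated), via dimethyl arylboronate 8 (not isolated)
Conditions: n-BuLi, THF, −78 °C; B(OMe)3, −78 °C to rt; AcOH, 30% H2O2, 0 °C to rt
Reagents that add atoms: hydrogen peroxide, OO
Why: Bromine–lithium exchange, borylation and boronate oxidation is a standard aryl bromide to phenol sequence that the base-stable acetonide should tolerate.

Step 4
Reactants: 9 2,2,6-trimethyl-1,3-benzodioxol-5-ol; 10 benzyl bromide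
Product: 11 5-(benzyloxy)-2,2,6-trimethyl-1,3-benzodioxole
Conditions: BnBr, K2CO3, DMF, rt
Reagents that add atoms: benzyl bromide, BrCc1ccccc1
Why: Williamson etherification protects the future lactone oxygen as a benzyl ether, which also serves as a directing group for the next metalation.

Step 5
Reactants: 11 5-(benzyloxy)-2,2,6-trimethyl-1,3-benzodioxole; 6 hydrogen peroxide
Product: 14 5-(benzyloxy)-2,2,6-trimethyl-1,3-benzodioxol-4-ol, via aryllithium 12 (not isolated), via dimethyl arylboronate 13 (not isolated)
Conditions: n-BuLi, THF, −20 to 0 °C; B(OMe)3, −78 °C to rt; AcOH, 30% H2O2, 0 °C to rt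
Reagents that add atoms: hydrogen peroxide, OO
Why: Directed ortho-metalation should occur at the ring CH flanked by the benzyloxy and dioxole oxygens (the most acidic position), and borylation/oxidation then installs the hydroxyl that becomes the diaryl ether oxygen.

Step 6
Reactants: 14 5-(benzyloxy)-2,2,6-trimethyl-1,3-benzodioxol-4-ol; 4 N-bromosuccinimide
Product: 15 5-(benzyloxy)-7-bromo-2,2,6-trimethyl-1,3-benzodioxol-4-ol
Conditions: NBS (1.0 equiv), CH2Cl2, −20 °C, dark
Reagents that add atoms: N-bromosuccinimide, O=C1CCC(=O)N1Br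
Why: Electrophilic bromination para to the free phenol can only take the single unsubstituted position of the ring, which is the carbon that will carry the acetyl group.

Step 7
Reactants: 16 2,6-difluoro-4-methylbenzaldehyde; 17 benzyl alcohol
Product: 18 2-(benzyloxy)-6-fluoro-4-methylbenzaldehyde
Conditions: BnOH (1.0 equiv), NaH, THF, 0 °C, alkoxide added to 16
Reagents that add atoms: benzyl alcohol, OCc1ccccc1
Why: SNAr at one of two equivalent fluorines ortho to the formyl group should stop after one substitution because the alkoxy group introduced deactivates the ring.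

Step 8
Reactants: 18 2-(benzyloxy)-6-fluoro-4-methylbenzaldehyde; 4 N-bromosuccinimide
Product: 19 6-(benzyloxy)-3-bromo-2-fluoro-4-methylbenzaldehyde
Conditions: NBS, DMF, rt, dark
Reagents that add atoms: N-bromosuccinimide, O=C1CCC(=O)N1Br
Why: Electrophilic bromination should go para to the benzyloxy group (ortho to fluorine), as 3-fluoroanisoles brominate para to the alkoxy group.

Step 9
Reactants: 19 6-(benzyloxy)-3-bromo-2-fluoro-4-methylbenzaldehyde; 20 carbon monoxide; 17 benzyl alcohol
Product: 21 benzyl 4-(benzyloxy)-2-fluoro-3-formyl-6-methylbenzoate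
Conditions: CO (1 atm), BnOH (1.5 equiv), Pd(OAc)2 (5 mol%), Xantphos (6 mol%), Et3N, toluene, 90 °C
Reagents that add atoms: carbon monoxide, [C-]#[O+]; benzyl alcohol, OCc1ccccc1
Why: Palladium-catalysed alkoxycarbonylation of the aryl bromide (oxidative addition to zerovalent palladium, CO insertion, alcoholysis) tolerates the aldehyde and the aryl fluoride and places the ester next to the fluorine.

Step 10
Reactants: 15 5-(benzyloxy)-7-bromo-2,2,6-trimethyl-1,3-benzodioxol-4-ol; 21 benzyl 4-(benzyloxy)-2-fluoro-3-formyl-6-methylbenzoate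
Product: 22 benzyl 4-(benzyloxy)-2-{[5-(benzyloxy)-7-bromo-2,2,6-trimethyl-1,3-benzodioxol-4-yl]oxy}-3-formyl-6-methylbenzoate
Conditions: Cs2CO3, DMSO, 60–80 °C, argon
Reagents that add atoms: none
Why: SNAr of the cesium phenoxide on a fluoride flanked by formyl and ester carbonyls (addition–elimination through a Meisenheimer complex) should form the diaryl ether, and only the intended oxygen can react because its neighbours are benzylated or tied in the acetonide.

Step 11
Reactants: 22 benzyl 4-(benzyloxy)-2-{[5-(benzyloxy)-7-bromo-2,2,6-trimethyl-1,3-benzodioxol-4-yl]oxy}-3-formyl-6-methylbenzoate; 23 tributyl(1-ethoxyvinyl)stannane; 24 water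
Product: 26 benzyl 2-{[7-acetyl-5-(benzyloxy)-2,2,6-trimethyl-1,3-benzodioxol-4-yl]oxy}-4-(benzyloxy)-3-formyl-6-methylbenzoate, via ethyl enol ether 25 (not isolated)
Conditions: PdCl2(PPh3)2 (10 mol%), toluene, 100 °C; then 1 M HCl, THF, rt
Reagents that add atoms: tributyl(1-ethoxyvinyl)stannane, CCCC[Sn](CCCC)(CCCC)C(=C)OCC; water, O
Why: Stille coupling with an acetyl anion equivalent followed by mild hydrolysis of the enol ether introduces the methyl ketone only after the basic SNAr step, so that no Claisen–Schmidt condensation with the formyl group can occur there.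

Step 12
Reactants: 26 benzyl 2-{[7-acetyl-5-(benzyloxy)-2,2,6-trimethyl-1,3-benzodioxol-4-yl]oxy}-4-(benzyloxy)-3-formyl-6-methylbenzoate
Product: 27 2-[(7-acetyl-5-hydroxy-2,2,6-trimethyl-1,3-benzodioxol-4-yl)oxy]-3-formyl-4-hydroxy-6-methylbenzoic acid
Conditions: H2 (1 atm), 10% Pd/C, EtOAc, rt, stopped after three equivalents of H2
Reagents that add atoms: none
Why: Hydrogenolysis should remove both benzyl ethers and the benzyl ester in one operation, while the hindered aryl aldehyde, the aryl ketone and the acetonide are expected to survive at atmospheric pressure in a neutral solvent.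

Step 13
Reactants: 27 2-[(7-acetyl-5-hydroxy-2,2,6-trimethyl-1,3-benzodioxol-4-yl)oxy]-3-formyl-4-hydroxy-6-methylbenzoic acid
Product: 28 acetyl acetonide depsidone
Conditions: DCC, DMAP (cat.), CH2Cl2 (0.005 M), 0 °C to rt
Reagents that add atoms: none
Why: Carbodiimide-mediated (Steglich-type) lactonisation at high dilution should close the seven-membered ring B onto the only free phenol ortho to the ether oxygen on ring C, the other ortho oxygen being locked in the acetonide and the ring A phenol being para to the carboxyl and hydrogen-bonded to the formyl group.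

Step 14
Reactants: 28 acetyl acetonide depsidone
Product: 31 target depsidone CNP0271978.0, via bis-silylated enol silane 29 (not isolated), via bis-silyl ether of the target 30 (not isolated)
Conditions: TMSOTf (2.5 equiv), Et3N (2.1 equiv), CH2Cl2 (0.005 M), −40 °C to rt; then 1 M HCl, THF, 0 °C
Reagents that add atoms: none
Why: Proposed new method: TMSOTf/Et3N converts the acetyl group into its trimethylsilyl enol ether and caps the ring A phenol (29); the slight excess of TMSOTf then silylates the dioxole oxygen on C8 and opens the ketal to the aryl oxocarbenium ion ArO(+)=CMe2 at O1, the enol silane carbon attacks the cationic carbon to forge C2–C3, loss of the silyl cation gives the C4 ketone and regenerates TMSOTf (30), and aqueous acid removes both silyl ethers. The closest known reaction types are the silyl enol ether Prins cyclisation to tetrahydropyran-4-ones, the Petasis–Ferrier rearrangement and the Mukaiyama aldol-type addition of enol silanes to ketals, here with the oxocarbenium ion generated by opening a catechol acetonide and not by condensation. Ring D closes in a 6-(enolendo)-endo-trig mode onto the oxocarbenium ion while the five-membered dioxole opens, so the step is a ring transposition that needs no external carbon source and also unmasks the C8 hydroxyl. No stereocentre is formed, because C2 carries two methyl groups and the target is achiral. The selectivity needed is productive over unproductive ketal ionisation and intra- over intermolecular capture: opening toward O8 gives a cation that cannot reach the enol silane and should simply reclose, the C5 methyl twists the enol silane out of the arene plane so that its π lobe points at the cationic carbon, enolisation removes the carbonyl that could chelate the Lewis acid and steer cleavage the wrong way, and high dilution suppresses Mukaiyama aldol addition to the hindered formyl group of a second molecule. The lactone and the diaryl ether are expected to be inert to TMSOTf at or below room temperature.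

**Compound list**

1 | 4-methylcatechol (4-methylbenzene-1,2-diol) | Cc1ccc(O)c(O)c1 | starting material
2 | 2,2-dimethoxypropane | COC(C)(C)OC | starting material
3 | 2,2,5-trimethyl-1,3-benzodioxole | Cc1ccc2OC(C)(C)Oc2c1 | intermediate
4 | N-bromosuccinimide | O=C1CCC(=O)N1Br | starting material
5 | 5-bromo-2,2,6-trimethyl-1,3-benzodioxole | Cc1cc2OC(C)(C)Oc2cc1Br | intermediate
6 | hydrogen peroxide | OO | starting material
7 | (2,2,6-trimethyl-1,3-benzodioxol-5-yl)lithium | [Li]c1cc2OC(C)(C)Oc2cc1C | intermediate
8 | dimethyl (2,2,6-trimethyl-1,3-benzodioxol-5-yl)boronate | COB(OC)c1cc2OC(C)(C)Oc2cc1C | intermediate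
9 | 2,2,6-trimethyl-1,3-benzodioxol-5-ol | Cc1cc2OC(C)(C)Oc2cc1O | intermediate
10 | benzyl bromide | BrCc1ccccc1 | starting material
11 | 5-(benzyloxy)-2,2,6-trimethyl-1,3-benzodioxole | Cc1cc2OC(C)(C)Oc2cc1OCc1ccccc1 | intermediate
12 | [5-(benzyloxy)-2,2,6-trimethyl-1,3-benzodioxol-4-yl]lithium | [Li]c1c(OCc2ccccc2)c(C)cc2OC(C)(C)Oc12 | intermediate
13 | dimethyl [5-(benzyloxy)-2,2,6-trimethyl-1,3-benzodioxol-4-yl]boronate | COB(OC)c1c(OCc2ccccc2)c(C)cc2OC(C)(C)Oc12 | intermediate
14 | 5-(benzyloxy)-2,2,6-trimethyl-1,3-benzodioxol-4-ol | Oc1c(OCc2ccccc2)c(C)cc2OC(C)(C)Oc12 | intermediate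
15 | 5-(benzyloxy)-7-bromo-2,2,6-trimethyl-1,3-benzodioxol-4-ol | Oc1c(OCc2ccccc2)c(C)c(Br)c2OC(C)(C)Oc12 | intermediate
16 | 2,6-difluoro-4-methylbenzaldehyde | Cc1cc(F)c(C=O)c(F)c1 | starting material
17 | benzyl alcohol | OCc1ccccc1 | starting material
18 | 2-(benzyloxy)-6-fluoro-4-methylbenzaldehyde | Cc1cc(F)c(C=O)c(OCc2ccccc2)c1 | intermediate
19 | 6-(benzyloxy)-3-bromo-2-fluoro-4-methylbenzaldehyde | Cc1cc(OCc2ccccc2)c(C=O)c(F)c1Br | intermediate
20 | carbon monoxide | [C-]#[O+] | starting material
21 | benzyl 4-(benzyloxy)-2-fluoro-3-formyl-6-methylbenzoate | Cc1cc(OCc2ccccc2)c(C=O)c(F)c1C(=O)OCc1ccccc1 | intermediate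
22 | benzyl 4-(benzyloxy)-2-{[5-(benzyloxy)-7-bromo-2,2,6-trimethyl-1,3-benzodioxol-4-yl]oxy}-3-formyl-6-methylbenzoate | Cc1cc(OCc2ccccc2)c(C=O)c(Oc2c(OCc3ccccc3)c(C)c(Br)c3OC(C)(C)Oc23)c1C(=O)OCc1ccccc1 | intermediate
23 | tributyl(1-ethoxyvinyl)stannane | CCCC[Sn](CCCC)(CCCC)C(=C)OCC | starting material
24 | water | O | starting material
25 | benzyl 4-(benzyloxy)-2-{[5-(benzyloxy)-7-(1-ethoxyvinyl)-2,2,6-trimethyl-1,3-benzodioxol-4-yl]oxy}-3-formyl-6-methylbenzoate | Cc1cc(OCc2ccccc2)c(C=O)c(Oc2c(OCc3ccccc3)c(C)c(C(=C)OCC)c3OC(C)(C)Oc23)c1C(=O)OCc1ccccc1 | intermediate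
26 | benzyl 2-{[7-acetyl-5-(benzyloxy)-2,2,6-trimethyl-1,3-benzodioxol-4-yl]oxy}-4-(benzyloxy)-3-formyl-6-methylbenzoate | Cc1cc(OCc2ccccc2)c(C=O)c(Oc2c(OCc3ccccc3)c(C)c(C(C)=O)c3OC(C)(C)Oc23)c1C(=O)OCc1ccccc1 | intermediate
27 | 2-[(7-acetyl-5-hydroxy-2,2,6-trimethyl-1,3-benzodioxol-4-yl)oxy]-3-formyl-4-hydroxy-6-methylbenzoic acid | Cc1cc(O)c(C=O)c(Oc2c(O)c(C)c(C(C)=O)c3OC(C)(C)Oc23)c1C(=O)O | intermediate
28 | acetyl acetonide depsidone: the depsidone (dibenzo[b,e][1,4]dioxepin-11-one) with ring A as in the target (methyl, hydroxyl, formyl) and ring C carrying, from the ester-oxygen carbon onward, methyl, acetyl, and a 2,2-dimethyl-1,3-dioxole fused across the next two carbons | Cc1cc(O)c(C=O)c2c1C(=O)Oc1c(C)c(C(C)=O)c3OC(C)(C)Oc3c1O2 | intermediate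
29 | bis-silylated enol silane: 28 with the ring A hydroxyl as trimethylsilyl ether and the acetyl group as 1-(trimethylsilyloxy)vinyl | Cc1cc(O[Si](C)(C)C)c(C=O)c2c1C(=O)Oc1c(C)c(C(=C)O[Si](C)(C)C)c3OC(C)(C)Oc3c1O2 | intermediate
30 | bis(trimethylsilyl) ether of the target (both phenols silylated) | Cc1cc(O[Si](C)(C)C)c(C=O)c2c1C(=O)Oc1c(C)c3c(c(O[Si](C)(C)C)c1O2)OC(C)(C)CC3=O | intermediate
31 | target depsidone CNP0271978.0: depsidone with ring A carrying methyl, hydroxyl and formyl, and ring C carrying a methyl next to the ester oxygen, a free hydroxyl next to the ether oxygen, and a fused 2,2-dimethyl-2,3-dihydropyran-4-one (carbonyl on the carbon next to the methyl-bearing carbon, ring oxygen on the carbon next to the hydroxyl-bearing carbon) | Cc1cc(O)c(C=O)c2c1C(=O)Oc1c(C)c3c(c(O)c1O2)OC(C)(C)CC3=O | target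

**Totals and risks**

Total step count: 14. Longest linear sequence: 11 steps (steps 1–6, then 10–14); steps 7–9 form the ring A branch.

Three steps most likely to fail:

1. Step 14 (proposed new method). What may go wrong: unproductive ketal ionisation (opening toward O8, or proton loss from the oxocarbenium ion to an isopropenyl ether) may outpace C–C bond formation, so that the acetonide is merely lost on work-up. The fallback uses known chemistry, sets out from 28 and returns at 31. Compound 28 is bis-silylated as in the route (TMSOTf, Et3N, CH2Cl2) and the enol silane is intercepted intermolecularly with 2,2-dimethoxypropane (2) under catalytic TMSOTf at −78 °C, a Mukaiyama aldol-type addition to a dimethyl ketal. Mild acidic work-up should then give the acetonide depsidone bearing a 3-methoxy-3-methylbutanoyl group in place of acetyl, F1. Treating F1 with TFA/H2O (9:1) at rt should remove the acetonide and eliminate methanol to the 3-methylbut-2-enoyl catechol depsidone F2, which is not isolated. Its hydroxyl ortho to the acyl group closes ring D by oxa-Michael addition (the classical chromanone closure, forming O1–C2), giving 31; the second catechol hydroxyl cannot reach the enone.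

2. Step 10. What may go wrong: slow addition of a hindered phenoxide to a fluoride flanked by two carbonyl groups, with competing attack on the benzyl ester or oxidation of the electron-rich phenoxide. The fallback changes the order of bond formation, sets out from 14 and 19 and returns at 22. The more nucleophilic, bromine-free phenol 14 is coupled by SNAr (Cs2CO3, DMSO) with the ester-free fluoride 19 to give 6-(benzyloxy)-2-{[5-(benzyloxy)-2,2,6-trimethyl-1,3-benzodioxol-4-yl]oxy}-3-bromo-4-methylbenzaldehyde F3. Its single aryl bromide is then carbonylated (CO, BnOH, Pd(OAc)2, Xantphos, Et3N) to benzyl 4-(benzyloxy)-2-{[5-(benzyloxy)-2,2,6-trimethyl-1,3-benzodioxol-4-yl]oxy}-3-formyl-6-methylbenzoate F4. NBS should then brominate the only free position of the electron-rich ring C, para to the aryloxy oxygen, to give 22.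

3. Step 11. What may go wrong: slow oxidative addition at a bromide flanked by methyl and the dioxole oxygen, leading to protodebromination or stannane decomposition in a polyfunctional substrate. The fallback installs the ketone before fragment union by organolithium chemistry, sets out from 15 and returns at 26. Phenol 15 is silylated (TBSCl, imidazole, DMF) to {[5-(benzyloxy)-7-bromo-2,2,6-trimethyl-1,3-benzodioxol-4-yl]oxy}(tert-butyl)dimethylsilane F5. Bromine–lithium exchange (t-BuLi, THF, −78 °C) and acylation with N-methoxy-N-methylacetamide should give 1-{6-(benzyloxy)-7-[(tert-butyldimethylsilyl)oxy]-2,2,5-trimethyl-1,3-benzodioxol-4-yl}ethan-1-one F6. TBAF then releases 1-[6-(benzyloxy)-7-hydroxy-2,2,5-trimethyl-1,3-benzodioxol-4-yl]ethan-1-one F7, which is joined to 21 by SNAr (Cs2CO3, DMSO, kept at or below 60 °C to limit aldol condensation) to give 26.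

**Further compounds**

F1 | step 14 | acetonide depsidone 28 with 3-methoxy-3-methylbutanoyl in place of acetyl | Cc1cc(O)c(C=O)c2c1C(=O)Oc1c(C)c(C(=O)CC(C)(C)OC)c3OC(C)(C)Oc3c1O2
F2 | step 14 | 3-methylbut-2-enoyl catechol depsidone (acetonide removed) | Cc1cc(O)c(C=O)c2c1C(=O)Oc1c(C)c(C(=O)C=C(C)C)c(O)c(O)c1O2
F3 | step 10 | 6-(benzyloxy)-2-{[5-(benzyloxy)-2,2,6-trimethyl-1,3-benzodioxol-4-yl]oxy}-3-bromo-4-methylbenzaldehyde | Cc1cc(OCc2ccccc2)c(C=O)c(Oc2c(OCc3ccccc3)c(C)cc3OC(C)(C)Oc23)c1Br
F4 | step 10 | benzyl 4-(benzyloxy)-2-{[5-(benzyloxy)-2,2,6-trimethyl-1,3-benzodioxol-4-yl]oxy}-3-formyl-6-methylbenzoate | Cc1cc(OCc2ccccc2)c(C=O)c(Oc2c(OCc3ccccc3)c(C)cc3OC(C)(C)Oc23)c1C(=O)OCc1ccccc1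
F5 | step 11 | {[5-(benzyloxy)-7-bromo-2,2,6-trimethyl-1,3-benzodioxol-4-yl]oxy}(tert-butyl)dimethylsilane | CC(C)(C)[Si](C)(C)Oc1c(OCc2ccccc2)c(C)c(Br)c2OC(C)(C)Oc12
F6 | step 11 | 1-{6-(benzyloxy)-7-[(tert-butyldimethylsilyl)oxy]-2,2,5-trimethyl-1,3-benzodioxol-4-yl}ethan-1-one | CC(=O)c1c(C)c(OCc2ccccc2)c(O[Si](C)(C)C(C)(C)C)c2OC(C)(C)Oc12
F7 | step 11 | 1-[6-(benzyloxy)-7-hydroxy-2,2,5-trimethyl-1,3-benzodioxol-4-yl]ethan-1-one | CC(=O)c1c(C)c(OCc2ccccc2)c(O)c2OC(C)(C)Oc12
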